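## The problem

The target (18) consists of two cyclohexane rings that are not fused but joined by a two-carbon bridge: C-7, a methylene on C-1 of ring A, and C-8, which carries an exocyclic methylidene and is bonded directly to C-1′ of ring B. In ring A (C-1 to C-6) the bridge on C-1 and the isopropenyl group on C-2 are trans-diequatorial, C-5 is a methyl carbinol and C-6 a secondary carbinol; the two hydroxyls are trans-diaxial and the C-6 hydroxyl is cis to C-7. In ring B (C-1′ to C-6′) the C-8 substituent on C-1′, the equatorial bromine on C-5′ and the axial hydroxyl of the methyl carbinol C-4′ all lie on one face. The seven stereocentres therefore form two clusters that the bridge insulates from each other. Inside ring A, C-1 and C-2 can control C-5 and C-6, because once they lock the chair a C-5/C-6 epoxide opens only in the diaxial sense. Inside ring B, C-1′ becomes a stereocentre only when C-3′ and C-5′ are told apart, which nothing in ring A can do, so an external chiral reagent is needed; the syn bromohydrin cannot come from anti opening of an epoxide or bromonium ion and points to an α-bromo ketone plus a methyl nucleophile. Rough treatment is ruled out by the bromohydrin (strong base causes ring contraction or elimination), by the tertiary alcohols and the two 1,1-disubstituted alkenes (strong acid dehydrates, hydrates or closes a cineole-type ether between the C-4′ hydroxyl and C-8), and by any free hydroxyl beside an alkene when electrophilic bromine is present (bromoetherification). The feature that opens the key step is that ring A is a p-menthane whose C-5/C-6 diol is the anti-dihydroxylation product of a C-5=C-6 alkene: that cyclohexene divides into a diene C-1–C-6–C-5–C-4 (methyl on C-5, bridge on C-1) and a two-carbon unit C-2–C-3 whose acetyl group on C-2 is one methylenation away from isopropenyl.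

## Retrosynthesis

**Ring A diol.** The last bonds cut are the two C–O bonds of ring A: 18 goes back to epoxide 17 (C-5–OH from water, C-6–O kept) and 17 to the trisubstituted alkene 16. Doing this oxidation last, instead of carrying a free or protected diol through the ring B chemistry, keeps hydroxyl groups away from the amide base and from N-bromosuccinimide and saves two protecting-group steps; afterwards the bromohydrin meets only dilute acid. Precursor 16 has two stereocentres and two hydroxyls fewer. The forward reaction must place the oxirane oxygen on the face of C-5=C-6 that carries C-7, because only that epoxide is opened by water at the tertiary C-5 in the diaxial mode. The substrate's own bias is weak, so a chiral ketone catalyst has to deliver the oxygen.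

**Ring B bromohydrin.** Next the C-4′–CH3 bond (16 to bromo ketone 15), the C-5′–Br bond (15 and its axial epimer 14 to silyl enol ether 13) and the enol ether itself (13 to ketone 12) are cut. Adding bromine and oxygen across a C-4′=C-5′ alkene is discarded because it can only give the anti bromohydrin. In 12 ring B is an achiral 4-substituted cyclohexanone, so three stereocentres disappear. Three things are asked of the forward direction: enantiotopos-selective deprotonation by a chiral lithium amide, an equatorial bromide cis to C-8, and methyl delivery trans to bromine.

**Functional-group adjustments.** Ketone 12 comes from ketal 11, the isopropenyl group of 11 from the acetyl group of 10 (C=CH2 bond, Wittig), and trans ketone 10 from its cis epimer 9 by equilibration at C-2. The ketal has to shield the ring B carbonyl from the ylide and must be gone before the enolisation, which fixes the order. Precursor 9 is simpler only in functional-group terms, but it is the direct product of the cycloaddition below. The forward steps are expected to be routine.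

**Key disconnection.** Cis ketone 9 is cut at C-1–C-2 and C-3–C-4 into triene 7 and methyl vinyl ketone 8. The competing choice, cycloaddition with a simpler diene and later attachment of C-8 and ring B, would need a C–C bond to be made beside two stereocentres; carrying ring B through the cycloaddition lets one step finish the whole carbon skeleton. The cut removes ring A and both of its first stereocentres and leaves an achiral triene and a commodity enone. The forward reaction must control the absolute configuration at C-2 by the catalyst, C-1 by the endo rule, and the regiochemistry by the diene substituents, and the acid-sensitive skipped triene must survive a strongly Lewis acidic catalyst.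

**Triene.** Triene 7 is cut at the bond between C-7 and the diene terminus (future C-1) into allylic bromide 4 and dienylboronate 6. The neighbouring cut at C-7–C-8 would need an ambident pentadienyl partner. Here the 2-substituted allyl unit of 4 has two identical termini, so regiochemistry cannot go wrong, and the E geometry is fixed in 6. Both fragments are small and achiral.

**Fragments.** Bromide 4 goes back through allylsilane 3 to the commercial ketal ester 1, whose carbonyl carbon becomes C-8: two C–C bonds by double addition of a silylmethyl Grignard reagent, a Peterson elimination, then bromodesilylation. Boronate 6 comes from hydroboration of the commercial enyne 5. This is shorter than building the allylic alcohol through an acrylate or an enol triflate, and it asks only for chemoselective addition to the ester and to the alkyne.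

## Roads not taken

Alternative 1: The cut is at both bonds to C-8, treated as a carbonyl carbon. A ring B secondary iodide A2, carbon monoxide A4 and a ring A primary alkylborane A3 (boron on C-7) would be joined by Pd(PPh3)4, K3PO4 and light in a carbonylative alkyl–alkyl coupling to give dialkyl ketone A1; no ring closes.
- Merits: it is more convergent than the chosen route, with two fragments of similar size, and all four ring A centres are fixed beforehand on a small fragment.
- Weak points: the step runs through a cyclohexyl radical and an acyl-palladium species, so direct coupling, reduction and β-hydride loss compete, and a secondary iodide with a β-branched borane sits at the unfavourable end of the scope. A3 is itself costly: it needs a ring A with four stereocentres and a C-7–B bond, most plausibly from face-selective hydroboration of an exocyclic alkene on C-1, which is a further stereochemical question. A1 must still be methylenated at a ketone flanked by two branched carbons, and ring B needs the same late enantiotopos selection as in the chosen plan.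
- Comparison: in convergence this road is better. Against it the chosen plan sets a catalytic key step that makes ring A and its first two stereocentres from achiral material while completing the skeleton.

Alternative 2: Only C-1–C-2 is cut. An acyclic alkylidene malonate A6, carrying the C-5/C-6 bis-silyl ether and a terminal prenyl alkene, would cyclise under FeCl3 on Al2O3 (or ZnBr2) in an intramolecular ene reaction: the alkene attacks the electrophilic C-1, a hydrogen migrates from one of its methyl groups, and ring A malonate A5 forms with the isopropenyl group in place.
- Merits: the diol stereochemistry would rest on asymmetric dihydroxylation of an acyclic trisubstituted alkene, which is more secure than the late epoxidation–hydrolysis of the chosen route, and no methylenation is needed.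
- Weak points: A5 carries a malonate where the target needs a single methylene joined to C-8 and ring B. Dealkoxycarbonylation, reduction, activation, coupling and methylenation would follow, which is more than the whole post-cycloaddition phase of the chosen route. The Lewis acid meets two silyl ethers close to the reacting centre, the induction from C-6 to C-1 cannot be predicted with confidence, and ring B is still untouched.
- Comparison: this road is better for the diol. The chosen plan sets against it a key step that delivers the complete skeleton with ring B attached.

Alternative 3: The cut is at C-1′–C-6′ and C-2′–C-3′. The same oxazaborolidinium catalysis would be applied to the other ring: silyloxydiene A9 adds to ring A vinyl ketone A8 and gives silyl enol ether A7.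
- Merits: C-1′ is set catalytically and the C-4′=C-5′ enol ether arrives regiodefined, ready for bromination. This answers the hardest question of the chosen plan better than a stoichiometric chiral lithium amide does.
- Weak points: A8 is a fully elaborated ring A whose four stereocentres must first be made by other means, so the cycloaddition no longer builds ring A. A vinyl ketone of this size polymerises readily. In A7 the new C-1′ centre is α to the C-8 ketone and can epimerise until that hindered ketone is methylenated in the presence of the enol ether. The catalyst must also override a chiral dienophile, and the equatorial-bromide and methyl-addition questions remain.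
- Comparison: this road is superior for ring B, the chosen plan for ring A. The chosen plan was preferred because its key step starts three steps from commercial materials and the late desymmetrisation costs one reagent, whereas A8 costs a separate multi-step synthesis.

Key step: step 5

Assumption: the sense of induction of the (S)-oxazaborolidinium catalyst (step 5), the (S,S)-lithium amide (step 9) and the D-fructose-derived ketone (step 12) is taken from the accepted transition-state models for these reagents; should any prove opposite on this substrate, its enantiomer is used and nothing else changes.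

Step 1
Reactants: 1 ethyl 1,4-dioxaspiro[4.5]decane-8-carboxylate
Product: 3 trimethyl[2-(1,4-dioxaspiro[4.5]decan-8-yl)prop-2-en-1-yl]silane, via bis(silylmethyl) carbinol 2 (not isolated)
Conditions: Me3SiCH2MgCl (3 equiv), CeCl3, THF, −78 → 23 °C; aq. NH4Cl; then SiO2, CH2Cl2, 23 °C
Reagents that add atoms: (trimethylsilyl)methylmagnesium chloride, C[Si](C)(C)C[Mg]Cl
Why: Double addition of the silylmethyl Grignard reagent to the ester (CeCl3 suppresses enolisation of the α-branched ester) followed by Peterson elimination of one β-silyl arm on silica gives the 2-substituted allylsilane; the dioxolane is inert to both operations.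

Step 2
Reactants: 3 trimethyl[2-(1,4-dioxaspiro[4.5]decan-8-yl)prop-2-en-1-yl]silane
Product: 4 8-(3-bromoprop-1-en-2-yl)-1,4-dioxaspiro[4.5]decane
Conditions: NBS, propylene oxide, CH2Cl2, −78 °C, dark
Reagents that add atoms: N-bromosuccinimide, O=C1CCC(=O)N1Br
Why: Electrophilic bromodesilylation of an allylsilane (SE2′): bromine adds to the terminal methylene and the β-silyl cation loses silicon; the allyl unit is symmetrical, so the transposition has no consequence, and cold, dark, acid-free conditions exclude radical bromination and ketal cleavage.

Step 3
Reactants: 5 2-methylbut-1-en-3-yne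
Product: 6 4,4,5,5-tetramethyl-2-[(1E)-3-methylbuta-1,3-dien-1-yl]-1,3,2-dioxaborolane
Conditions: HBpin, Cp2Zr(H)Cl (5 mol %), Et3N (10 mol %), neat, sealed tube, 40 °C
Reagents that add atoms: pinacolborane, [H]B1OC(C)(C)C(C)(C)O1
Why: Zirconium-catalysed syn hydroboration of the terminal alkyne puts boron on the terminus and gives the (E)-dienylboronate; the 1,1-disubstituted alkene of the enyne is far less reactive towards Zr–H addition.

Step 4
Reactants: 4 8-(3-bromoprop-1-en-2-yl)-1,4-dioxaspiro[4.5]decane; 6 4,4,5,5-tetramethyl-2-[(1E)-3-methylbuta-1,3-dien-1-yl]-1,3,2-dioxaborolane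
Product: 7 8-[(4E)-6-methylhepta-1,4,6-trien-2-yl]-1,4-dioxaspiro[4.5]decane
Conditions: Pd(PPh3)4 (5 mol %), K3PO4, THF/H2O, 60 °C
Reagents that add atoms: none
Why: Suzuki–Miyaura coupling of an allylic bromide with an alkenylboronate; the π-allyl palladium intermediate from 4 has two identical termini, so only one skipped triene can form, and the E geometry of the boronate is retained.

Step 5
Reactants: 7 8-[(4E)-6-methylhepta-1,4,6-trien-2-yl]-1,4-dioxaspiro[4.5]decane; 8 methyl vinyl ketone (but-3-en-2-one)
Product: 9 cis (endo) adduct 1-[(1R,2S)-4-methyl-2-{2-(1,4-dioxaspiro[4.5]decan-8-yl)prop-2-en-1-yl}cyclohex-3-en-1-yl]ethan-1-one (ring locants: C-1 S, C-2 R; acetyl cis to C-7)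
Conditions: (S)-B-(o-tolyl)oxazaborolidine from (S)-α,α-diphenylprolinol (20 mol %), HNTf2 (18 mol %), CH2Cl2, −78 → −40 °C
Reagents that add atoms: none
Why: The N-protonated oxazaborolidine binds methyl vinyl ketone at boron through the carbonyl lone pair syn to the vinyl group, the s-trans enone being held by an α-C–H···O contact to the ring oxygen, and this lowers the LUMO enough for a concerted, asynchronous, suprafacial [4π+2π] cycloaddition with the s-cis diene of 7 at low temperature; the closest known reaction type is the oxazaborolidinium-catalysed Diels–Alder addition of acyclic 2-substituted and 1,3-disubstituted dienes to vinyl ketones and acrylates. Ring A closes intermolecularly in one step as a six-membered ring by formation of C-1–C-2 and C-3–C-4. C-2 is set by the catalyst: the phenyl group cis to the bound enone covers one face of the C=C and the diene adds to the open face, which for the (S)-catalyst is predicted to give C-2 R. C-1 is set relative to C-2 by the endo transition state (acetyl under the diene) together with the E geometry of the diene, which give the cis adduct and hence C-1 S. The step needs regio-, endo- and enantiofacial selectivity and chemoselectivity for the diene: the alkyl group on the diene terminus and the methyl group on the future C-5 both make the unsubstituted terminus (future C-4) the most nucleophilic carbon, so it bonds to the enone β-carbon, and the isolated 1,1-disubstituted alkene at C-8 is not part of a diene and stays untouched. The acid is kept below the amount of oxazaborolidine so that no free HNTf2 can protonate the triene or the ketal.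

Step 6
Reactants: 9 cis (endo) adduct (C-1 S, C-2 R)
Product: 10 trans ketone 1-[(1S,2S)-4-methyl-2-{2-(1,4-dioxaspiro[4.5]decan-8-yl)prop-2-en-1-yl}cyclohex-3-en-1-yl]ethan-1-one (ring locants: C-1 S, C-2 S; acetyl trans to C-7)
Conditions: NaOMe (0.3 equiv), MeOH, 23 °C
Reagents that add atoms: none
Why: Reversible enolisation at C-2 equilibrates the cis adduct to the trans isomer, in which both ring substituents are pseudo-equatorial; C-1 is not acidic and keeps its configuration, and residual cis ketone can be resubmitted.

Step 7
Reactants: 10 trans ketone (C-1 S, C-2 S)
Product: 11 8-{3-[(1S,6S)-3-methyl-6-(prop-1-en-2-yl)cyclohex-2-en-1-yl]prop-1-en-2-yl}-1,4-dioxaspiro[4.5]decane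
Conditions: Ph3PCH3Br, KOtBu, THF, 0 → 23 °C
Reagents that add atoms: methyltriphenylphosphonium bromide, C[P+](c1ccccc1)(c1ccccc1)c1ccccc1.[Br-]
Why: Wittig methylenation of a methyl ketone; the ylide is basic, but C-2 already holds its thermodynamically preferred configuration, and the ketal keeps the ring B carbonyl out of reach.

Step 8
Reactants: 11 8-{3-[(1S,6S)-3-methyl-6-(prop-1-en-2-yl)cyclohex-2-en-1-yl]prop-1-en-2-yl}-1,4-dioxaspiro[4.5]decane
Product: 12 4-{3-[(1S,6S)-3-methyl-6-(prop-1-en-2-yl)cyclohex-2-en-1-yl]prop-1-en-2-yl}cyclohexan-1-one
Conditions: 1 M aq. HCl, THF, 23 °C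
Reagents that add atoms: water, O
Why: Acid-catalysed hydrolysis of the dioxolane; dilute acid at room temperature is expected to leave the trisubstituted and the 1,1-disubstituted alkenes unprotonated.

Step 9
Reactants: 12 4-{3-[(1S,6S)-3-methyl-6-(prop-1-en-2-yl)cyclohex-2-en-1-yl]prop-1-en-2-yl}cyclohexan-1-one
Product: 13 {[(4R)-4-{3-[(1S,6S)-3-methyl-6-(prop-1-en-2-yl)cyclohex-2-en-1-yl]prop-1-en-2-yl}cyclohex-1-en-1-yl]oxy}trimethylsilane (enol double bond C-4′=C-5′)
Conditions: (S,S)-bis(1-phenylethyl)amine, n-BuLi, THF, −78 °C; TMSCl, then 12, −100 → −78 °C
Reagents that add atoms: chlorotrimethylsilane, C[Si](C)(C)Cl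
Why: Enantiotopos-selective deprotonation of a 4-substituted cyclohexanone by a C2-symmetric chiral lithium amide with in situ silylation; removing the axial α-hydrogen on C-5′ rather than C-3′ fixes C-1′ as R. The (S,S)-base is chosen because the (R,R)-base is known to give (S)-enol silanes from 4-alkylcyclohexanones; with ring A already enantiopure, the selectivity appears as a diastereomer ratio.

Step 10
Reactants: 13 silyl enol ether (C-1′ R, double bond C-4′=C-5′)
Product: 15 equatorial bromo ketone (2R,4R)-2-bromo-4-{3-[(1S,6S)-3-methyl-6-(prop-1-en-2-yl)cyclohex-2-en-1-yl]prop-1-en-2-yl}cyclohexan-1-one, via axial bromo ketone 14 (not isolated)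
Conditions: NBS, THF, −78 °C; then LiBr, DMF, 23 °C
Reagents that add atoms: N-bromosuccinimide, O=C1CCC(=O)N1Br
Why: Bromination of the silyl enol ether places bromine regiospecifically on C-5′, and the enol ether is far more nucleophilic than the three other alkenes. Axial attack gives first the axial bromide 14 (trans to C-8); bromide exchange (SN2 inversion at the α-carbon) in a polar solvent is expected to shift the mixture towards the more polar equatorial epimer 15, with 14 separated and recycled.

Step 11
Reactants: 15 equatorial bromo ketone (C-1′ R, C-5′ R)
Product: 16 (1S,2R,4R)-2-bromo-1-methyl-4-{3-[(1S,6S)-3-methyl-6-(prop-1-en-2-yl)cyclohex-2-en-1-yl]prop-1-en-2-yl}cyclohexan-1-ol (ring B: C-1′ R, C-4′ S, C-5′ R; hydroxyl axial and cis to bromine)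
Conditions: MeMgBr, Et2O/toluene, −78 °C; aq. NH4Cl at −78 °C
Reagents that add atoms: methylmagnesium bromide, C[Mg]Br
Why: Grignard addition to an α-bromo ketone: attack anti to the C–Br bond (Cornforth/Felkin–Anh) and the preference of methyl nucleophiles for the equatorial trajectory both place methyl trans to bromine, giving the axial carbinol cis to the equatorial bromide. The cold quench prevents rearrangement of the bromo alkoxide.

Step 12
Reactants: 16 ring B bromohydrin with ring A alkene
Product: 17 C-5/C-6 epoxide of 16 with the oxygen on the face of C-7, anti to isopropenyl (ring A: C-1 R, C-2 S, C-5 S, C-6 R)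
Conditions: D-fructose-derived Shi ketone (30 mol %), Oxone (2KHSO5·KHSO4·K2SO4), K2CO3, Bu4NHSO4, MeCN/CH2(OMe)2/aq. Na2B4O7 buffer (pH 10.5), 0 °C
Reagents that add atoms: potassium peroxymonosulfate, [K+].[O-]S(=O)(=O)OO
Why: Shi epoxidation by the chiral dioxirane is selective for the one trisubstituted alkene over the two 1,1-disubstituted ones. The spiro transition state of the D-fructose-derived ketone is expected to deliver oxygen to the face of C-5=C-6 that carries C-7, against the weak substrate bias; the cis bromohydrin cannot close to an epoxide and should tolerate the cold buffer.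

Step 13
Reactants: 17 C-5/C-6 epoxide (oxygen on the face of C-7)
Product: 18 target
Conditions: HClO4 (0.1 M aq., cat.), THF/H2O, 0 °C
Reagents that add atoms: water, O
Why: Acid-catalysed epoxide hydrolysis under Fürst–Plattner control: with C-1 and C-2 equatorial, water attacks the tertiary C-5 anti to the oxirane oxygen and gives the diaxial diol directly, inverting C-5 and leaving the C-6 oxygen cis to C-7. Dilute acid at 0 °C is used so that the 1,1-disubstituted alkenes and the ring B carbinol are not ionised.

Compound list

1 | ethyl 1,4-dioxaspiro[4.5]decane-8-carboxylate | CCOC(=O)C1CCC2(CC1)OCCO2 | starting material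
2 | 2-(1,4-dioxaspiro[4.5]decan-8-yl)-1,3-bis(trimethylsilyl)propan-2-ol | C[Si](C)(C)CC(O)(C[Si](C)(C)C)C1CCC2(CC1)OCCO2 | intermediate (not isolated)
3 | trimethyl[2-(1,4-dioxaspiro[4.5]decan-8-yl)prop-2-en-1-yl]silane | C=C(C[Si](C)(C)C)C1CCC2(CC1)OCCO2 | intermediate
4 | 8-(3-bromoprop-1-en-2-yl)-1,4-dioxaspiro[4.5]decane | C=C(CBr)C1CCC2(CC1)OCCO2 | intermediate
5 | 2-methylbut-1-en-3-yne | C=C(C)C#C | starting material
6 | 4,4,5,5-tetramethyl-2-[(1E)-3-methylbuta-1,3-dien-1-yl]-1,3,2-dioxaborolane | C=C(C)/C=C/B1OC(C)(C)C(C)(C)O1 | intermediate
7 | 8-[(4E)-6-methylhepta-1,4,6-trien-2-yl]-1,4-dioxaspiro[4.5]decane | C=C(C)/C=C/CC(=C)C1CCC2(CC1)OCCO2 | intermediate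
8 | methyl vinyl ketone (but-3-en-2-one) | C=CC(C)=O | starting material
9 | cis (endo) adduct, 1-[(1R,2S)-4-methyl-2-{2-(1,4-dioxaspiro[4.5]decan-8-yl)prop-2-en-1-yl}cyclohex-3-en-1-yl]ethan-1-one | C=C(C[C@@H]1[C@H](C(C)=O)CCC(C)=C1)C1CCC2(CC1)OCCO2 | intermediate
10 | trans ketone, 1-[(1S,2S)-4-methyl-2-{2-(1,4-dioxaspiro[4.5]decan-8-yl)prop-2-en-1-yl}cyclohex-3-en-1-yl]ethan-1-one | C=C(C[C@@H]1[C@@H](C(C)=O)CCC(C)=C1)C1CCC2(CC1)OCCO2 | intermediate
11 | 8-{3-[(1S,6S)-3-methyl-6-(prop-1-en-2-yl)cyclohex-2-en-1-yl]prop-1-en-2-yl}-1,4-dioxaspiro[4.5]decane | C=C(C[C@@H]1[C@@H](C(=C)C)CCC(C)=C1)C1CCC2(CC1)OCCO2 | intermediate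
12 | 4-{3-[(1S,6S)-3-methyl-6-(prop-1-en-2-yl)cyclohex-2-en-1-yl]prop-1-en-2-yl}cyclohexan-1-one | C=C(C[C@@H]1[C@@H](C(=C)C)CCC(C)=C1)C1CCC(=O)CC1 | intermediate
13 | {[(4R)-4-{3-[(1S,6S)-3-methyl-6-(prop-1-en-2-yl)cyclohex-2-en-1-yl]prop-1-en-2-yl}cyclohex-1-en-1-yl]oxy}trimethylsilane | C=C(C[C@@H]1[C@@H](C(=C)C)CCC(C)=C1)[C@@H]1CCC(O[Si](C)(C)C)=CC1 | intermediate
14 | axial bromo ketone, (2S,4R)-2-bromo-4-{3-[(1S,6S)-3-methyl-6-(prop-1-en-2-yl)cyclohex-2-en-1-yl]prop-1-en-2-yl}cyclohexan-1-one | C=C(C[C@@H]1[C@@H](C(=C)C)CCC(C)=C1)[C@@H]1CCC(=O)[C@@H](Br)C1 | intermediate (not isolated)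
15 | equatorial bromo ketone, (2R,4R)-2-bromo-4-{3-[(1S,6S)-3-methyl-6-(prop-1-en-2-yl)cyclohex-2-en-1-yl]prop-1-en-2-yl}cyclohexan-1-one | C=C(C[C@@H]1[C@@H](C(=C)C)CCC(C)=C1)[C@@H]1CCC(=O)[C@H](Br)C1 | intermediate
16 | (1S,2R,4R)-2-bromo-1-methyl-4-{3-[(1S,6S)-3-methyl-6-(prop-1-en-2-yl)cyclohex-2-en-1-yl]prop-1-en-2-yl}cyclohexan-1-ol | C=C(C[C@@H]1[C@@H](C(=C)C)CCC(C)=C1)[C@@H]1CC[C@](C)(O)[C@H](Br)C1 | intermediate
17 | C-5/C-6 epoxide of 16, oxygen on the face of C-7 (C-1 R, C-2 S, C-5 S, C-6 R) | C=C(C[C@@H]1[C@@H](C(=C)C)CC[C@]2(C)O[C@H]12)[C@@H]1CC[C@](C)(O)[C@H](Br)C1 | intermediate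
18 | target | C=C(C[C@@H]1[C@@H](C(=C)C)CC[C@@](C)(O)[C@@H]1O)[C@@H]1CC[C@](C)(O)[C@H](Br)C1 | target

Total step count: 13. Longest linear sequence: 12 steps (steps 1, 2 and 4 to 13, from ester 1); step 3 is the one-step side branch.

Least certain steps

Step 5 (key step). The most likely failure is acid-induced oligomerisation or double-bond migration of the skipped triene by the strongly acidic catalyst before cycloaddition. Facial selectivity could also erode if the enone is activated outside the chiral pocket by traces of free acid. Fallback: auxiliary control in place of catalyst control. Triene 7 is combined with (S)-3-acryloyl-4-benzyl-1,3-oxazolidin-2-one and Et2AlCl in CH2Cl2 at −78 °C; the chelated s-cis imide is attacked endo on the face away from the benzyl group and should give the endo imide adduct F1. Me(MeO)NH·HCl with AlMe3 then converts it into the N-methoxy-N-methylamide F2, and MeMgBr gives cis ketone 9, where the route is rejoined.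

Step 9. The two α-methylene groups of 12 differ only through the remote ring A, so discrimination by the amide base may be incomplete, and the resulting remote diastereomers would be very hard to separate. Fallback: enamine catalysis instead of a stoichiometric base. Ketone 12 is brominated directly with 4,4-dibromo-2,6-di-tert-butylcyclohexa-2,5-dienone under a C2-symmetric chiral amine (the trans-4,5-diphenylimidazolidine enantiomer that delivers C-1′ R, with benzoic acid). The catalyst selects the α-carbon and the face, which gives bromo ketone 14 without passing through 13; equilibration as in step 10 returns to 15. This fallback makes no compound outside the list (F0).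

Step 10. The epimer equilibrium may not lie far enough on the side of the equatorial bromide, because the axial α-bromo ketone is favoured by dipole opposition and may persist even in DMF; long exposure also invites dehydrobromination. Fallback: kinetic instead of thermodynamic control. The mixture of 14 and 15 is silylated towards the brominated carbon (TMSOTf, Et3N, CH2Cl2, 0 °C) to the bromo enol silane F3. Desilylation with TBAF in the presence of AcOH at −78 °C then protonates the enolate from the axial direction, which leaves bromine equatorial and returns 15.

Step 11. Methyl may be delivered in part from the axial direction (syn to bromine), and the basic Grignard reagent may enolise 15, which would leak through the faster-reacting axial epimer 14 into the wrong ring B series. Fallback: methyl transfer from a neutral, non-basic titanium reagent under steric approach control in place of carbanionic addition. MeTi(OiPr)3 (from MeLi and ClTi(OiPr)3) in hexane/CH2Cl2 at −20 → 23 °C takes 15 to 16; no compound outside the list is made (F0).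

Step 12. Facial selectivity may be poor, because reagent control opposes the substrate's own bias and the C-1 substituent sits next to the reacting carbon; slow turnover would also let the 1,1-disubstituted alkenes compete. Fallback: give up face control and rely on convergence. mCPBA with NaHCO3 in CH2Cl2 at 0 °C converts 16 into a mixture of 17 and its diastereomer, the epoxide with oxygen anti to C-7 F4. Under the conditions of step 13, 17 opens at C-5 and F4 at the secondary C-6, each in the diaxial mode, so both should give 18, as the two limonene 1,2-oxides give one diaxial diol. The fallback sets out from 16 and returns at 18.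

Further compounds

F1 | step 5 | endo imide adduct, (4S)-4-benzyl-3-[(1R,2S)-4-methyl-2-{2-(1,4-dioxaspiro[4.5]decan-8-yl)prop-2-en-1-yl}cyclohex-3-ene-1-carbonyl]-1,3-oxazolidin-2-one | C=C(C[C@@H]1[C@H](C(=O)N2[C@@H](Cc3ccccc3)COC2=O)CCC(C)=C1)C1CCC2(CC1)OCCO2
F2 | step 5 | (1R,2S)-N-methoxy-N,4-dimethyl-2-{2-(1,4-dioxaspiro[4.5]decan-8-yl)prop-2-en-1-yl}cyclohex-3-ene-1-carboxamide | C=C(C[C@@H]1[C@H](C(=O)N(C)OC)CCC(C)=C1)C1CCC2(CC1)OCCO2
F0 | step 9 | none | none
F3 | step 10 | bromo enol silane, {[(4R)-2-bromo-4-{3-[(1S,6S)-3-methyl-6-(prop-1-en-2-yl)cyclohex-2-en-1-yl]prop-1-en-2-yl}cyclohex-1-en-1-yl]oxy}trimethylsilane | C=C(C[C@@H]1[C@@H](C(=C)C)CCC(C)=C1)[C@@H]1CCC(O[Si](C)(C)C)=C(Br)C1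
F0 | step 11 | none | none
F4 | step 12 | C-5/C-6 epoxide of 16 with the oxygen anti to C-7 (C-5 R, C-6 S) | C=C(C[C@@H]1[C@@H](C(=C)C)CC[C@@]2(C)O[C@@H]12)[C@@H]1CC[C@](C)(O)[C@H](Br)C1
A1 | alternative 1 | dialkyl ketone joining bis(triethylsilyl)-protected ring A and ketal-protected ring B | O=C(C[C@@H]1[C@@H](C(=C)C)CC[C@@](C)(O[Si](CC)(CC)CC)[C@@H]1O[Si](CC)(CC)CC)C1CCC2(CC1)OCCO2
A2 | alternative 1 | 8-iodo-1,4-dioxaspiro[4.5]decane | IC1CCC2(CC1)OCCO2
A3 | alternative 1 | ring A B-alkyl-9-borabicyclo[3.3.1]nonane (boron on C-7) | B1(C[C@@H]2[C@@H](C(=C)C)CC[C@@](C)(O[Si](CC)(CC)CC)[C@@H]2O[Si](CC)(CC)CC)C2CCCC1CCC2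
A4 | alternative 1 | carbon monoxide | [C-]#[O+]
A5 | alternative 2 | ring A malonate with trans isopropenyl and diaxial silyloxy groups | COC(=O)C(C(=O)OC)[C@@H]1[C@@H](C(=C)C)CC[C@@](C)(O[Si](C)(C)C(C)(C)C)[C@@H]1O[Si](C)(C)C(C)(C)C
A6 | alternative 2 | acyclic alkylidene malonate with bis(tert-butyldimethylsilyl) ether and prenyl terminus | COC(=O)C(C(=O)OC)=C[C@@H](O[Si](C)(C)C(C)(C)C)[C@](C)(O[Si](C)(C)C(C)(C)C)CCC=C(C)C
A7 | alternative 3 | ring B triisopropylsilyl enol ether, acyl-linked to ring A | O=C(C[C@@H]1[C@@H](C(=C)C)CC[C@@](C)(O[Si](CC)(CC)CC)[C@@H]1O[Si](CC)(CC)CC)[C@@H]1CCC(O[Si](C(C)C)(C(C)C)C(C)C)=CC1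
A8 | alternative 3 | ring A vinyl ketone | C=CC(=O)C[C@@H]1[C@@H](C(=C)C)CC[C@@](C)(O[Si](CC)(CC)CC)[C@@H]1O[Si](CC)(CC)CC
A9 | alternative 3 | 2-(triisopropylsilyloxy)buta-1,3-diene | C=CC(=C)O[Si](C(C)C)(C(C)C)C(C)C
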